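**Retrosynthetic overview**
- The target, 3,5-dibromo-2-(2,4-dibromophenoxy)phenol, is taken back to its C1 pinacol boronate; C–B oxidation is the last step.
- The feature the strategy rests on is the phenol ring: C1 (OH), C2 (OAr), C3 (Br), C5 (Br). The hydroxyl is meta to both bromines, a pattern that bromination of a 2-aryloxyphenol cannot deliver.
- This ring is cut at C2–C3 and C1–C6. C3(Br)–C4(H)–C5(Br)–C6(H) come from C3–C6 of 3,5-dibromo-2-pyrone; C2 (oxygen-bearing) and C1 (boron-bearing) come from a (2,4-dibromophenoxy)ethynyl boronate. A [4+2] cycloaddition followed by loss of CO2 builds the ring.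
- The pyrone comes from coumalic acid. The alkynylboronate comes from 2,4-dibromophenol by O-vinylation, bromination/dehydrobromination, a second dehydrobromination and amide-base borylation.
- Ring order: the dibromophenoxy ring is bought; the phenol ring is the only ring constructed, in the key step.

Key step: step 6

Assumption: the target has no stereocentre and no resolvable axis, so the "single enantiomer" is the achiral compound as drawn and nothing has to be controlled.
Remark on the chemistry: alkyllithium reagents are kept out of the main route because of the aryl C–Br bonds; the ynol ether is made by eliminations with non-exchanging bases.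

**Step 1**
Reactants: 1 coumalic acid (2-oxo-2H-pyran-5-carboxylic acid)
Product: 2 3,5-dibromo-2H-pyran-2-one
Conditions: NBS (2.5 equiv), LiOAc (1.2 equiv), MeCN–H2O (9:1), rt
Reagents that add atoms: N-bromosuccinimide, O=C1CCC(=O)N1Br
Why: One-pot electrophilic bromination at the nucleophilic C3 of the pyrone and Hunsdiecker-type ipso-bromodecarboxylation of the C5 carboxylate, a known conversion of coumalic acid.

**Step 2**
Reactants: 3 2,4-dibromophenol; 4 2,4,6-trivinylcyclotriboroxane–pyridine complex (0.67 equiv)
Product: 5 2,4-dibromo-1-(ethenyloxy)benzene
Conditions: Cu(OAc)2 (1 equiv, turned over by air), pyridine (10 equiv), CH2Cl2, air, rt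
Reagents that add atoms: none
Why: Chan–Lam oxidative O-vinylation, in which phenoxide and a vinyl group from the boroxine couple on copper at room temperature, conditions under which aryl bromides are inert.

**Step 3**
Reactants: 5 2,4-dibromo-1-(ethenyloxy)benzene
Product: 7 2,4-dibromo-1-{[(Z)-2-bromoethenyl]oxy}benzene, via 1,2-dibromoethyl ether 6 (not isolated)
Conditions: Br2 (1.05 equiv), CH2Cl2, −78 °C; then Et3N (2.5 equiv), −78 °C → rt
Reagents that add atoms: bromine, BrBr
Why: Electrophilic addition of bromine to the enol ether double bond (much faster than attack on the deactivated ring) gives the α,β-dibromo ether, whose labile α-bromide leaves with a β-hydrogen in an amine-mediated dehydrobromination; the Z isomer should predominate and any E isomer converges in step 4.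

**Step 4**
Reactants: 7 2,4-dibromo-1-{[(Z)-2-bromoethenyl]oxy}benzene
Product: 8 2,4-dibromo-1-(ethynyloxy)benzene
Conditions: KOtBu (1.3 equiv), THF, −78 → 0 °C; cold aqueous work-up, used at once as a solution
Reagents that add atoms: none
Why: Base-induced anti β-elimination (dehydrohalogenation) of a 2-bromovinyl ether, the classical entry to aryl ethynyl ethers, with a base that neither exchanges aryl bromides nor metalates the ring.

**Step 5**
Reactants: 8 2,4-dibromo-1-(ethynyloxy)benzene; 9 2-isopropoxy-4,4,5,5-tetramethyl-1,3,2-dioxaborolane
Product: 12 2-[(2,4-dibromophenoxy)ethynyl]-4,4,5,5-tetramethyl-1,3,2-dioxaborolane, via lithium aryloxyacetylide 10 (not isolated), via lithium alkynyl(isopropoxy)borate 11 (not isolated)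
Conditions: LiHMDS (1.05 equiv), THF, −78 °C; 9 (1.1 equiv), −78 °C; HCl (1.0 M in Et2O, 1.1 equiv), −78 °C → rt; filter, concentrate, use crude
Reagents that add atoms: none
Why: Standard alkynylboronate synthesis by alkyne deprotonation, addition of the acetylide to the borate ester and anhydrous acid release of isopropanol from the ate complex; the silylamide is too weak to metalate the aryl C–H between the two bromines and cannot undergo bromine–lithium exchange.

**Step 6**
Reactants: 2 3,5-dibromo-2H-pyran-2-one; 12 2-[(2,4-dibromophenoxy)ethynyl]-4,4,5,5-tetramethyl-1,3,2-dioxaborolane (1.3 equiv)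
Product: 14 2-[3,5-dibromo-2-(2,4-dibromophenoxy)phenyl]-4,4,5,5-tetramethyl-1,3,2-dioxaborolane, via bridged bicyclic lactone 13 (not isolated)
Conditions: toluene, 120 °C, sealed tube, N2
Reagents that add atoms: none
Why: Proposed new method: a 1-aryloxy-alkynylboronate has not been used as the 2π partner of a 2-pyrone, but its push–pull polarisation (oxygen donates, the vacant boron orbital accepts) makes the boron-bearing carbon the nucleophilic terminus, which should bond first to the electrophilic C6 of the pyrone while the oxygen-bearing carbon closes onto the bromine-bearing C3 in a concerted, asynchronous, inverse-demand [4+2] cycloaddition. The closest known reaction type is the thermal Diels–Alder/retro-Diels–Alder reaction of 2-pyrones with alkynylboronates to give arylboronates, supported by cycloadditions of 3,5-dibromo-2-pyrone with enol ethers, which place the oxygen-bearing carbon next to C3 in the same sense. The carbocycle is closed by this intermolecular [4+2] cycloaddition across pyrone C3 and C6 (new bonds C2–C3 and C1–C6 in target numbering) to give bridged lactone 13, and is aromatised by irreversible retro-[4+2] loss of CO2. No stereocentre has to be controlled, since the two bridgehead centres of racemic 13 vanish on aromatisation. The selectivity needed is head-to-tail regiochemistry (boron carbon to C6, aryloxy carbon to C3), which the matched polarisation of alkyne and pyrone should secure; no metal or base is present, so the four C–Br bonds and the C–B bond are untouched.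

**Step 7**
Reactants: 14 2-[3,5-dibromo-2-(2,4-dibromophenoxy)phenyl]-4,4,5,5-tetramethyl-1,3,2-dioxaborolane
Product: 15 3,5-dibromo-2-(2,4-dibromophenoxy)phenol
Conditions: 30% aq H2O2, aq NaOH, THF, 0 °C → rt; then aq NH4Cl
Reagents that add atoms: hydrogen peroxide, OO
Why: Oxidation of the aryl C–B bond by hydroperoxide (1,2-aryl shift from boron to oxygen, then hydrolysis of the borate), which leaves aryl bromides and the diaryl ether untouched under cold, dilute basic conditions.

**Compound list**
1 | coumalic acid (2-oxo-2H-pyran-5-carboxylic acid) | O=C(O)c1ccc(=O)oc1 | starting material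
2 | 3,5-dibromo-2H-pyran-2-one | O=c1occ(Br)cc1Br | intermediate
3 | 2,4-dibromophenol | Oc1ccc(Br)cc1Br | starting material
4 | 2,4,6-trivinylcyclotriboroxane–pyridine complex | C=CB1OB(C=C)OB(C=C)O1.c1ccncc1 | starting material
5 | 2,4-dibromo-1-(ethenyloxy)benzene | C=COc1ccc(Br)cc1Br | intermediate
6 | 2,4-dibromo-1-(1,2-dibromoethoxy)benzene (racemic, not isolated) | BrCC(Br)Oc1ccc(Br)cc1Br | intermediate
7 | 2,4-dibromo-1-{[(Z)-2-bromoethenyl]oxy}benzene | Br/C=C\Oc1ccc(Br)cc1Br | intermediate
8 | 2,4-dibromo-1-(ethynyloxy)benzene | C#COc1ccc(Br)cc1Br | intermediate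
9 | 2-isopropoxy-4,4,5,5-tetramethyl-1,3,2-dioxaborolane | CC(C)OB1OC(C)(C)C(C)(C)O1 | starting material
10 | lithium 2-(2,4-dibromophenoxy)ethynide (not isolated) | [Li]C#COc1ccc(Br)cc1Br | intermediate
11 | lithium [(2,4-dibromophenoxy)ethynyl](isopropoxy)(pinacolato)borate (not isolated) | [Li+].CC(C)O[B-]1(C#COc2ccc(Br)cc2Br)OC(C)(C)C(C)(C)O1 | intermediate
12 | 2-[(2,4-dibromophenoxy)ethynyl]-4,4,5,5-tetramethyl-1,3,2-dioxaborolane | CC1(C)OB(C#COc2ccc(Br)cc2Br)OC1(C)C | intermediate
13 | 4,7-dibromo-5-(2,4-dibromophenoxy)-6-(4,4,5,5-tetramethyl-1,3,2-dioxaborolan-2-yl)-2-oxabicyclo[2.2.2]octa-5,7-dien-3-one (racemic, not isolated) | O=C1OC2C(Br)=CC1(Br)C(Oc3ccc(Br)cc3Br)=C2B4OC(C)(C)C(C)(C)O4 | intermediate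
14 | 2-[3,5-dibromo-2-(2,4-dibromophenoxy)phenyl]-4,4,5,5-tetramethyl-1,3,2-dioxaborolane | CC1(C)OB(OC1(C)C)c1cc(Br)cc(Br)c1Oc1ccc(Br)cc1Br | intermediate
15 | 3,5-dibromo-2-(2,4-dibromophenoxy)phenol | Oc1cc(Br)cc(Br)c1Oc1ccc(Br)cc1Br | target

**Step count**
Total steps: 7. Longest linear sequence: 6 (steps 2–7, from 2,4-dibromophenol 3).

**Steps most likely to fail**

1. Step 6 (cycloaddition/CO2 extrusion). The alkynylboronate may decompose thermally or lose boron before it reacts, the cycloaddition may be too slow at temperatures the ynol ether tolerates, or the partners may combine with the opposite regiochemistry. The fallback forms the diaryl ether by SNAr and the hydroxyl by a Dakin-type oxidation, both known chemistry. It sets out from 2,4-dibromophenol 3, which is heated with commercial 3,5-dibromo-2-fluorobenzaldehyde (O=Cc1cc(Br)cc(Br)c1F) and K2CO3 in DMAc at 90–110 °C. The fluoride, activated by the ortho aldehyde, should be displaced to give 3,5-dibromo-2-(2,4-dibromophenoxy)benzaldehyde F1. Baeyer–Villiger oxidation with mCPBA in CH2Cl2, where aryl migration is favoured by the ortho aryloxy donor, should give 3,5-dibromo-2-(2,4-dibromophenoxy)phenyl formate F2. Methanolysis with K2CO3 in MeOH then returns to the route at target 15.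

2. Step 5 (borylation). The acid used to break the ate complex may add to the ynol ether, or the push–pull alkynylboronate may protodeboronate during isolation. The fallback sets out from 8 and uses a copper- or zinc-catalysed dehydrogenative C–H borylation with pinacolborane (B1OC(C)(C)C(C)(C)O1) in toluene. It is free of base and protic acid and releases only dihydrogen. It returns to the route at 12, which is taken on as a crude solution into step 6; no new compound is made (F0).

3. Step 4 (terminal ynol ether). The free aryl ethynyl ether may oligomerise on concentration, the minor E isomer may eliminate sluggishly, or tert-butoxide may add to the triple bond. The fallback avoids the free terminal alkyne. It sets out from 3, which with trichloroethylene and K2CO3 in DMF at 60–70 °C should give 2,4-dibromo-1-{[(E)-1,2-dichloroethenyl]oxy}benzene F3. Treatment with n-BuLi (2.1 equiv) in Et2O at −78 °C should effect β-elimination to the chloroalkyne and chlorine–lithium exchange. Ether and low temperature are chosen because bromine–lithium exchange of aryl bromides is slow under these conditions, though this remains the weak point of the fallback. It returns to the route at lithium acetylide 10, which is borylated in the same flask as in step 5 to give 12.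

**Further compounds**
F1 | step 6 | 3,5-dibromo-2-(2,4-dibromophenoxy)benzaldehyde | O=Cc1cc(Br)cc(Br)c1Oc1ccc(Br)cc1Br
F2 | step 6 | 3,5-dibromo-2-(2,4-dibromophenoxy)phenyl formate | O=COc1cc(Br)cc(Br)c1Oc1ccc(Br)cc1Br
F0 | step 5 | none | none
F3 | step 4 | 2,4-dibromo-1-{[(E)-1,2-dichloroethenyl]oxy}benzene | Cl/C=C(/Cl)Oc1ccc(Br)cc1Br
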